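I count everything in one unit, the fraction of the substrate charged.

    substrate + initiating radical → capped initiator + first chain carrier (k1 = 1.64 × 10⁵ M⁻¹ s⁻¹)
    reagent + released group ⇌ idle adduct, settled at all times (K2 = 49 M⁻¹)
    reagent + first chain carrier → product + second chain carrier (k3 = 88400 M⁻¹ s⁻¹)
    substrate + second chain carrier → released group + first chain carrier (k4 = 3.56 × 10⁷ M⁻¹ h⁻¹)
    initiator → 2 initiating radical (k5 = 0.0114 h⁻¹)
    2 first chain carrier → ended chains (k6 = 2.2 × 10⁷ M⁻¹ s⁻¹)

- violet: substrate 10 mM; reagent 0.700 equiv; initiator 1.1 mol%; time 2.5 d
- teal: substrate 10 mM; reagent 0.910 equiv; initiator 1.1 mol%; time 2.5 d

- in percentages every species weighs as the substrate in it: one ended chains counts as two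
- for released group the idle adduct is counted in
- two of one species on the left: rate k times its square, two consumed each time
- run time (violet): 2.5 d

- part of the substrate that has reacted at the end, violet
- part of the substrate that has reacted at the end, teal
- what raising the equivalents of reagent from its lowest to its highest value here does to the part of the substrate that has reacted (changes below 5 percentage points count as none) (it falls / it rises / no change)

Each reagent that a first chain carrier takes costs one substrate in the next step, when the second chain carrier turns back into a first. Each initiating radical costs one substrate on arrival. So the part reacted is the reagent spent plus the radicals made. The large term comes straight from the recipe, and the small one is the correction to reckon. I assume that the chain spends the reagent, the limiting reagent here, within the time.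

Two extreme versions of violet can be solved in the head, both with the chain spending the reagent: one where the initiating radicals take a vanishing share of the substrate, and one where every initiator has broken. The first is a limit of the sum, not a flask that can be run:

vanishing share for the radicals: 70.0%
every initiator broken: 72.2%

The real flask lies between them, and the initiator's clock says where. Its half-life by the breaking step is 2.53 d, close to the run time of 2.5 d, so half of it has broken. Two radicals per initiator, times the loading, times the part broken, gives 1.09%. This is the capping share, the fraction of the substrate taken by initiating radicals. The recipes carry the same loading, so it serves both:

violet: 70.0% + 1.09% = 71.1%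
teal: 91.0% + 1.09% = 92.1%

The forecast gives 71.1% for violet (range 70% to 72%) and 92.1% for teal (range 90.5% to 93%), and says it rises, on the ground that “essentially all the reagent is used up”.

The simulation gives 71.1% for violet and 92.1% for teal; as for the part reacted, it rises by 21 percentage points.

Neither flask has come to rest. At the end violet has 0% of its reagent left, yet 50% of its initiator. The capping share also serves a neighbour of teal charged with 0.360 equiv, where 37.1% is reckoned and the flask gives 37.1%. Over ten times the time the share grows to 2.20%, which adds 1.1 points. At 25.0 d violet has reacted 72.2% and teal 93.2%, with 0.107% of violet's initiator left.

The constants are assumed; the rest is arithmetic.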